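**Strategy.** The target, 8-(3,4-dimethoxyphenyl)-2,6-dimethoxy-1,4-naphthoquinone, is achiral. Everything rests on opening the quinone ring (C1, C2, C3, C4, C4a, C8a) at the C4–C4a bond: C1–C4 with their oxygen pattern (C=O, C–OMe, C–H, C=O) are the four carbons of methyl semisquarate, and C8a/C4a are the ipso and free ortho carbons of the biaryl arene. The key step heats a 4-aryl-4-hydroxy-3-methoxycyclobutenone: 4π opening to a vinylketene and 6π closure onto the arene expand the four-membered ring to the six-membered ring, and oxidation in the same flask delivers the quinone. The precursor is assembled by adding the biaryl-2-yllithium to the more electrophilic carbonyl of the semisquarate.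

Key step: step 4

Remark: the target has no stereocentre, so the "single enantiomer" is the achiral compound itself; the carbinol centre of 8 and the ring-fusion centre of 10 are racemic and are destroyed in step 4.

**Step 1**
Reactants: 1 1-bromo-2-iodo-4-methoxybenzene (4-bromo-3-iodoanisole); 2 (3,4-dimethoxyphenyl)boronic acid
Product: 3 2-bromo-3',4',5-trimethoxy-1,1'-biphenyl
Conditions: Pd(PPh3)4 (3 mol%), 2 M aq. Na2CO3, DME, 80 °C
Reagents that add atoms: none
Why: Suzuki–Miyaura coupling in which oxidative addition of Pd(0) into the C–I bond is much faster than into the C–Br bond, so only the iodide should be replaced and the bromide is kept for step 3.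

**Step 2**
Reactants: 4 3,4-dimethoxycyclobut-3-ene-1,2-dione (dimethyl squarate)
Product: 6 3-methoxycyclobut-3-ene-1,2-dione (methyl semisquarate), via hydroxycyclobutenone 5 (not isolated)
Conditions: LiAlH(OtBu)3 (1.05 equiv), THF, −78 °C; 1 M HCl quench; crude in CH2Cl2, conc. HCl (cat.), rt
Reagents that add atoms: water, O (oxygen of the new carbonyl group)
Why: Hydride 1,2-addition to one of the two equivalent carbonyls, then acid-induced ionisation of the allylic alcohol, hydration of the methoxy-stabilised cyclobutenyl cation and loss of methanol (reductive 1,3-carbonyl transposition of a squarate ester) should give the semisquarate; the stereocentre of 5 is racemic and is lost.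

**Step 3**
Reactants: 3 2-bromo-3',4',5-trimethoxy-1,1'-biphenyl; 6 3-methoxycyclobut-3-ene-1,2-dione
Product: 8 4-[2-(3,4-dimethoxyphenyl)-4-methoxyphenyl]-4-hydroxy-3-methoxycyclobut-2-en-1-one (racemic), via aryllithium 7 (not isolated)
Conditions: 3, n-BuLi (1.05 equiv), THF, −78 °C, 20 min; cannulate into 6 (1.2 equiv), THF, −78 °C; sat. aq. NH4Cl at −78 °C
Reagents that add atoms: none
Why: Bromine–lithium exchange followed by 1,2-addition of the aryllithium to the ketone-like carbonyl next to the methoxy-bearing carbon, which is more electrophilic than the vinylogous ester carbonyl, should give the carbinol regioselectively; the new quaternary stereocentre forms as a racemate and is destroyed in step 4.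

**Step 4**
Reactants: 8 4-[2-(3,4-dimethoxyphenyl)-4-methoxyphenyl]-4-hydroxy-3-methoxycyclobut-2-en-1-one
Product: 12 8-(3,4-dimethoxyphenyl)-2,6-dimethoxynaphthalene-1,4-dione (target), via vinylketene 9 (not isolated), via bicyclic dienone 10 (not isolated), via hydroquinone 11 (not isolated)
Conditions: degassed p-xylene (0.02 M), 138 °C; then concentrate, Ag2O (2 equiv), Na2SO4, Et2O, rt
Reagents that add atoms: none
Why: Heating triggers conrotatory 4π electrocyclic opening of the cyclobutenone C1–C4 bond, in which the donor hydroxyl rotates outward (torquoselectivity) so that the aryl group ends up cis to the ketene in vinylketene 9. A thermally allowed disrotatory 6π electrocyclisation then joins the ketene carbon to the free ortho carbon of the anisole ring (six-membered ring, closed by C–C bond formation between the future C4 and C4a), giving dienone 10, whose tautomerisation restores aromaticity as hydroquinone 11. This is the Moore rearrangement (thermal ring expansion of 4-aryl-4-hydroxycyclobutenones), a four-to-six ring expansion that takes the ipso and ortho carbons of the aryl group into the ring. No stereocentre remains, because the carbinol centre of 8 becomes sp2 in 9 and the transient C4a–H centre of 10 is erased by enolisation. Site selectivity is secured because the second ortho position carries the dimethoxyphenyl group and closure onto that remote ring would need an eight-membered transition state, while high dilution should suppress ketene oligomerisation. Ag2O then dehydrogenates the electron-rich hydroquinone to quinone 12 without touching the aryl methyl ethers.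

**Compound list**
1 | 1-bromo-2-iodo-4-methoxybenzene | COc1ccc(Br)c(I)c1 | starting material
2 | (3,4-dimethoxyphenyl)boronic acid | COc1ccc(B(O)O)cc1OC | starting material
3 | 2-bromo-3',4',5-trimethoxy-1,1'-biphenyl | COc1ccc(Br)c(-c2ccc(OC)c(OC)c2)c1 | intermediate
4 | 3,4-dimethoxycyclobut-3-ene-1,2-dione (dimethyl squarate) | COC1=C(OC)C(=O)C1=O | starting material
5 | 4-hydroxy-2,3-dimethoxycyclobut-2-en-1-one (racemic) | COC1=C(OC)C(=O)C1O | intermediate (not isolated)
6 | 3-methoxycyclobut-3-ene-1,2-dione | COC1=CC(=O)C1=O | intermediate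
7 | [2-(3,4-dimethoxyphenyl)-4-methoxyphenyl]lithium | [Li]c1ccc(OC)cc1-c1ccc(OC)c(OC)c1 | intermediate (not isolated)
8 | 4-[2-(3,4-dimethoxyphenyl)-4-methoxyphenyl]-4-hydroxy-3-methoxycyclobut-2-en-1-one (racemic) | COC1=CC(=O)C1(O)c1ccc(OC)cc1-c1ccc(OC)c(OC)c1 | intermediate
9 | (3Z)-4-[2-(3,4-dimethoxyphenyl)-4-methoxyphenyl]-4-hydroxy-3-methoxybuta-1,3-dien-1-one (aryl cis to the ketenyl carbon) | O=C=C/C(OC)=C(/O)c1ccc(OC)cc1-c1ccc(OC)c(OC)c1 | intermediate (not isolated)
10 | 5-(3,4-dimethoxyphenyl)-4-hydroxy-3,7-dimethoxynaphthalen-1(8aH)-one (racemic) | O=C1C=C(OC)C(O)=C2C(-c3ccc(OC)c(OC)c3)=CC(OC)=CC12 | intermediate (not isolated)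
11 | 8-(3,4-dimethoxyphenyl)-2,6-dimethoxynaphthalene-1,4-diol | COc1cc(O)c2cc(OC)cc(-c3ccc(OC)c(OC)c3)c2c1O | intermediate (not isolated)
12 | 8-(3,4-dimethoxyphenyl)-2,6-dimethoxynaphthalene-1,4-dione | COC1=CC(=O)c2cc(OC)cc(-c3ccc(OC)c(OC)c3)c2C1=O | target

**Total step count:** 4
**Longest linear sequence:** 3 steps (steps 1, 3, 4; equally steps 2, 3, 4)

**Steps most likely to fail**

1. Step 4 (key step). If 6π closure onto the twisted, ortho-substituted arene is slow, the reversible ring opening may leak through the hydroxyl-inward ketene, which lactonises to a butenolide, or the aldoketene may oligomerise. The fallback sets out from 8 and removes the free hydroxyl. Silylation (TMSOTf, Et3N, CH2Cl2, −78 °C) should give 4-[2-(3,4-dimethoxyphenyl)-4-methoxyphenyl]-3-methoxy-4-(trimethylsilyloxy)cyclobut-2-en-1-one F1. Thermolysis in p-xylene should then pass through the silyloxy vinylketene F2 and the silyloxy dienone F3 to 5-(3,4-dimethoxyphenyl)-3,7-dimethoxy-4-(trimethylsilyloxy)naphthalen-1-ol F4. Oxidation with PhI(OAc)2 in MeCN/H2O at 0 °C, with loss of the silyl group, comes back to the route at 12.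

2. Step 3. The hindered, strongly basic biaryl-2-yllithium may remove the acidic vinylic proton of 6 or add twice instead of adding once to the ketone carbonyl. The fallback sets out from 6 and makes the biaryl bond last. Commercial 1-bromo-2-chloro-4-methoxybenzene F5 undergoes Br/Li exchange (n-BuLi, THF, −90 °C) to the smaller, less basic (2-chloro-4-methoxyphenyl)lithium F6. Its addition to 6 should give 4-(2-chloro-4-methoxyphenyl)-4-hydroxy-3-methoxycyclobut-2-en-1-one F7. Thermolysis and Ag2O oxidation as in step 4 should proceed through (3Z)-4-(2-chloro-4-methoxyphenyl)-4-hydroxy-3-methoxybuta-1,3-dien-1-one F8, 5-chloro-4-hydroxy-3,7-dimethoxynaphthalen-1(8aH)-one F9 and 8-chloro-2,6-dimethoxynaphthalene-1,4-diol F10 to 8-chloro-2,6-dimethoxynaphthalene-1,4-dione F11. Suzuki–Miyaura coupling of F11 with 2 (Pd(OAc)2, SPhos, anhydrous K3PO4, toluene, 90 °C) comes back to the route at 12; compounds 1 and 3 are then not needed.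

3. Step 2. The small dimethyl ester may be over-reduced, and the water-soluble methyl semisquarate may be lost by hydrolysis of its vinylogous ester during the aqueous acid stage. The fallback sets out from commercial diisopropyl squarate (3,4-diisopropoxycyclobut-3-ene-1,2-dione) F12. The same reduction and acid transposition should pass through 4-hydroxy-2,3-diisopropoxycyclobut-2-en-1-one F13 to the lipophilic, easily extracted 3-isopropoxycyclobut-3-ene-1,2-dione F14. Deliberate hydrolysis (6 M HCl, rt, then lyophilisation) should give semisquaric acid (3-hydroxycyclobut-3-ene-1,2-dione) F15. Anhydrous O-methylation with trimethyl orthoformate in refluxing MeOH, worked up by evaporation only, comes back to the route at 6.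

**Further compounds**
F1 | step 4 | 4-[2-(3,4-dimethoxyphenyl)-4-methoxyphenyl]-3-methoxy-4-(trimethylsilyloxy)cyclobut-2-en-1-one (racemic) | COC1=CC(=O)C1(O[Si](C)(C)C)c1ccc(OC)cc1-c1ccc(OC)c(OC)c1
F2 | step 4 | (3Z)-4-[2-(3,4-dimethoxyphenyl)-4-methoxyphenyl]-3-methoxy-4-(trimethylsilyloxy)buta-1,3-dien-1-one | O=C=C/C(OC)=C(/O[Si](C)(C)C)c1ccc(OC)cc1-c1ccc(OC)c(OC)c1
F3 | step 4 | 5-(3,4-dimethoxyphenyl)-3,7-dimethoxy-4-(trimethylsilyloxy)naphthalen-1(8aH)-one (racemic) | O=C1C=C(OC)C(O[Si](C)(C)C)=C2C(-c3ccc(OC)c(OC)c3)=CC(OC)=CC12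
F4 | step 4 | 5-(3,4-dimethoxyphenyl)-3,7-dimethoxy-4-(trimethylsilyloxy)naphthalen-1-ol | COc1cc(O)c2cc(OC)cc(-c3ccc(OC)c(OC)c3)c2c1O[Si](C)(C)C
F5 | step 3 | 1-bromo-2-chloro-4-methoxybenzene | COc1ccc(Br)c(Cl)c1
F6 | step 3 | (2-chloro-4-methoxyphenyl)lithium | [Li]c1ccc(OC)cc1Cl
F7 | step 3 | 4-(2-chloro-4-methoxyphenyl)-4-hydroxy-3-methoxycyclobut-2-en-1-one (racemic) | COC1=CC(=O)C1(O)c1ccc(OC)cc1Cl
F8 | step 3 | (3Z)-4-(2-chloro-4-methoxyphenyl)-4-hydroxy-3-methoxybuta-1,3-dien-1-one | O=C=C/C(OC)=C(/O)c1ccc(OC)cc1Cl
F9 | step 3 | 5-chloro-4-hydroxy-3,7-dimethoxynaphthalen-1(8aH)-one (racemic) | O=C1C=C(OC)C(O)=C2C(Cl)=CC(OC)=CC12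
F10 | step 3 | 8-chloro-2,6-dimethoxynaphthalene-1,4-diol | COc1cc(O)c2cc(OC)cc(Cl)c2c1O
F11 | step 3 | 8-chloro-2,6-dimethoxynaphthalene-1,4-dione | COC1=CC(=O)c2cc(OC)cc(Cl)c2C1=O
F12 | step 2 | 3,4-diisopropoxycyclobut-3-ene-1,2-dione (diisopropyl squarate) | CC(C)OC1=C(OC(C)C)C(=O)C1=O
F13 | step 2 | 4-hydroxy-2,3-diisopropoxycyclobut-2-en-1-one (racemic) | CC(C)OC1=C(OC(C)C)C(=O)C1O
F14 | step 2 | 3-isopropoxycyclobut-3-ene-1,2-dione | CC(C)OC1=CC(=O)C1=O
F15 | step 2 | 3-hydroxycyclobut-3-ene-1,2-dione (semisquaric acid) | OC1=CC(=O)C1=O
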